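**Plan**

- Germacrane numbering: C1 ring ketone, C2 furanone CH, C3 furanone C–O, C4(Me)=C5, C6 lactone O–CH, C7, C8 ester carbon, C9 CH2, C10 quaternary C(Me)–O, C11=C13 methylene, C12 lactone C=O. Retrosynthetic cuts: the C8 ester, then the 12,6-lactone, then C2–C1 and O–C10 of the furanone together, which also opens the ten-membered carbocycle.
- Enabling feature: O6 on C6 lies five atoms from C2 across the cis C4=C5 bond. C1 can therefore be parked on O6 as a seven-membered lactone (C1–C10–C9–C8–C7–C6–O6, a ring absent from the target) and handed to C2 through a seven-membered transition state. The 3(2H)-furanone is the cyclic enol ether of the C1/C3 diketone, whose enolate oxygen then closes on the α′-carbon C10, which carries a mesylate.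
- Forward: fragment A (C4–C7, C11–C13) and fragment B (C8–C10, C1) are joined by a boron aldol (C7–C8). O8 silylation, C6 reduction, C1 oxidation and lactonisation give the seven-membered lactone; Stille coupling adds C3/C2; mesylation; then ring expansion with furanone closure makes the ten-membered ring and its oxygen bridge at once. Lactone switch to C12, desilylation and esterification finish the route.
- Stereochemistry: C10 from (R)-2-methylglycidol, inverted in the key step; C7 and C8 from the Ipc2B syn-aldol; C6 from CBS reduction; 4Z from hydroalumination–iodination of but-2-yn-1-ol; the E side chain from a DABCO allylic transposition.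

Key step: step 16

Assumption: in step 8 the reagent sign is written as (−)-Ipc2BOTf; what is meant is the enantiomer whose Z-enolate gives the drawn 7,8-syn adduct by Paterson's chair model.

**Route**

Step 1
Reactants: 1 but-2-yn-1-ol
Product: 2 (2Z)-3-iodobut-2-en-1-ol
Conditions: NaAlH2(OCH2CH2OCH3)2, THF, 0 °C to rt; then I2, −78 to 0 °C
Reagents that add atoms: iodine, II
Why: Trans-hydroalumination of the propargylic alcohol places aluminium on C3 anti to the new C2–H, and iodinolysis with retention gives the Z-vinyl iodide that fixes the 4,5-cis geometry.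

Step 2
Reactants: 2 (2Z)-3-iodobut-2-en-1-ol
Product: 3 (2Z)-3-iodobut-2-enal
Conditions: MnO2, CH2Cl2, rt
Reagents that add atoms: none
Why: Allylic oxidation with MnO2 should give the enal without touching the vinyl iodide or the double-bond geometry.

Step 3
Reactants: 3 (2Z)-3-iodobut-2-enal; 4 tert-butyl 2-(bromomethyl)prop-2-enoate
Product: 5 tert-butyl (5Z)-4-hydroxy-6-iodo-2-methylidenehept-5-enoate (racemic at C4)
Conditions: In powder, THF/H2O (1:1), rt
Reagents that add atoms: none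
Why: Indium-mediated Barbier allylation adds the allylindium from 4 in 1,2-fashion to the enal with allylic transposition; the racemic carbinol centre is removed in step 4.

Step 4
Reactants: 5 tert-butyl (5Z)-4-hydroxy-6-iodo-2-methylidenehept-5-enoate
Product: 6 tert-butyl (5Z)-6-iodo-2-methylidene-4-oxohept-5-enoate
Conditions: Dess–Martin periodinane, NaHCO3, CH2Cl2, 0 °C
Reagents that add atoms: none
Why: Dess–Martin oxidation gives the ketone under buffered, non-enolising conditions, so the β,γ-unsaturated ester should not move into conjugation.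

Step 5
Reactants: 7 [(2R)-2-methyloxiran-2-yl]methanol
Product: 8 (2S)-2-methylpent-4-ene-1,2-diol
Conditions: vinylmagnesium bromide (3 equiv), CuI (10 mol%), THF, −30 to 0 °C
Reagents that add atoms: vinylmagnesium bromide, C=C[Mg]Br
Why: CuI-catalysed Grignard opening of the epoxide at its unsubstituted carbon (SN2) leaves the quaternary stereocentre from the chiral pool untouched.

Step 6
Reactants: 8 (2S)-2-methylpent-4-ene-1,2-diol
Product: 9 (4S)-2,2,4-trimethyl-4-(prop-2-en-1-yl)-1,3-dioxolane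
Conditions: 2,2-dimethoxypropane, PPTS (cat.), CH2Cl2, rt
Reagents that add atoms: 2,2-dimethoxypropane, COC(C)(C)OC
Why: Acid-catalysed transketalisation protects the primary and the tertiary hydroxyl together as one dioxolane.

Step 7
Reactants: 9 (4S)-2,2,4-trimethyl-4-(prop-2-en-1-yl)-1,3-dioxolane
Product: 10 2-[(4S)-2,2,4-trimethyl-1,3-dioxolan-4-yl]acetaldehyde
Conditions: O3, CH2Cl2, −78 °C; then PPh3
Reagents that add atoms: ozone, [O-][O+]=O
Why: Ozonolysis with reductive work-up cleaves the terminal alkene to the aldehyde.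

Step 8
Reactants: 6 tert-butyl (5Z)-6-iodo-2-methylidene-4-oxohept-5-enoate; 10 2-[(4S)-2,2,4-trimethyl-1,3-dioxolan-4-yl]acetaldehyde
Product: 11 tert-butyl (3S,5Z)-3-{(1R)-1-hydroxy-2-[(4S)-2,2,4-trimethyl-1,3-dioxolan-4-yl]ethyl}-6-iodo-2-methylidene-4-oxohept-5-enoate
Conditions: (−)-Ipc2BOTf, iPr2NEt, CH2Cl2, −78 °C; then 10, −78 to −20 °C; H2O2, MeOH, pH 7 buffer, 0 °C
Reagents that add atoms: none
Why: Paterson boron aldol, in which the Ipc2B Z-enolate of 6 (only C7 is enolisable) adds through a chair transition state to give the 7,8-syn adduct, the Ipc ligands choosing the enolate face so that C7 is S and C8 is R beside the fixed 10S centre.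

Step 9
Reactants: 11 tert-butyl (3S,5Z)-3-{(1R)-1-hydroxy-2-[(4S)-2,2,4-trimethyl-1,3-dioxolan-4-yl]ethyl}-6-iodo-2-methylidene-4-oxohept-5-enoate
Product: 12 tert-butyl (3S,5Z)-3-{(1R)-1-[(tert-butyldimethylsilyl)oxy]-2-[(4S)-2,2,4-trimethyl-1,3-dioxolan-4-yl]ethyl}-6-iodo-2-methylidene-4-oxohept-5-enoate
Conditions: TBSOTf, 2,6-lutidine, CH2Cl2, −78 °C
Reagents that add atoms: tert-butyldimethylsilyl trifluoromethanesulfonate, CC(C)(C)[Si](C)(C)OS(=O)(=O)C(F)(F)F
Why: Low-temperature silylation of the only free hydroxyl blocks O8, so that only O6 can lactonise later, and prevents retro-aldol cleavage.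

Step 10
Reactants: 12 tert-butyl (3S,5Z)-3-{(1R)-1-[(tert-butyldimethylsilyl)oxy]-2-[(4S)-2,2,4-trimethyl-1,3-dioxolan-4-yl]ethyl}-6-iodo-2-methylidene-4-oxohept-5-enoate
Product: 13 tert-butyl (3R,4R,5Z)-3-{(1R)-1-[(tert-butyldimethylsilyl)oxy]-2-[(4S)-2,2,4-trimethyl-1,3-dioxolan-4-yl]ethyl}-4-hydroxy-6-iodo-2-methylidenehept-5-enoate
Conditions: (S)-2-methyl-CBS-oxazaborolidine, catecholborane, toluene, −78 °C
Reagents that add atoms: none
Why: Corey–Bakshi–Shibata reduction, in which the iodoalkenyl group acts as the large substituent and the (S)-oxazaborolidine should deliver hydride 1,2 to give the 4R allylic alcohol (C6 of the target) under reagent control.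

Step 11
Reactants: 13 tert-butyl (3R,4R,5Z)-3-{(1R)-1-[(tert-butyldimethylsilyl)oxy]-2-[(4S)-2,2,4-trimethyl-1,3-dioxolan-4-yl]ethyl}-4-hydroxy-6-iodo-2-methylidenehept-5-enoate
Product: 14 tert-butyl (3R,4R,5Z)-3-{(1R,3S)-1-[(tert-butyldimethylsilyl)oxy]-3,4-dihydroxy-3-methylbutyl}-4-hydroxy-6-iodo-2-methylidenehept-5-enoate
Conditions: AcOH/THF/H2O (3:1:1), 40 °C
Reagents that add atoms: none
Why: Mild aqueous acid hydrolyses the dioxolane while the hindered secondary TBS ether and the tert-butyl ester should survive.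

Step 12
Reactants: 14 tert-butyl (3R,4R,5Z)-3-{(1R,3S)-1-[(tert-butyldimethylsilyl)oxy]-3,4-dihydroxy-3-methylbutyl}-4-hydroxy-6-iodo-2-methylidenehept-5-enoate
Product: 15 (2S,4R,5R,6R,7Z)-5-[3-(tert-butoxy)-3-oxoprop-1-en-2-yl]-4-[(tert-butyldimethylsilyl)oxy]-2,6-dihydroxy-8-iodo-2-methylnon-7-enoic acid
Conditions: TEMPO (cat.), NaClO2, NaOCl (cat.), MeCN/pH 6.7 phosphate buffer, 35 °C
Reagents that add atoms: sodium chlorite, [Na+].[O-]Cl=O
Why: TEMPO-catalysed chlorite oxidation (Zhao conditions) takes the primary alcohol to the acid and should leave the secondary allylic and the tertiary hydroxyl untouched.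

Step 13
Reactants: 15 (2S,4R,5R,6R,7Z)-5-[3-(tert-butoxy)-3-oxoprop-1-en-2-yl]-4-[(tert-butyldimethylsilyl)oxy]-2,6-dihydroxy-8-iodo-2-methylnon-7-enoic acid
Product: 16 tert-butyl 2-{(2R,3R,4R,6S)-4-[(tert-butyldimethylsilyl)oxy]-6-hydroxy-2-[(1Z)-2-iodoprop-1-en-1-yl]-6-methyl-7-oxooxepan-3-yl}prop-2-enoate
Conditions: 2,4,6-Cl3C6H2COCl, Et3N, THF, rt; then DMAP, toluene (0.002 M), 80 °C
Reagents that add atoms: none
Why: Yamaguchi lactonisation, in which the mixed anhydride is attacked at high dilution by O6, the only reactive hydroxyl (O8 is silylated, O10 is tertiary, the tert-butyl ester does not lactonise), closing the seven-membered lactone with retention at C6.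

Step 14
Reactants: 16 tert-butyl 2-{(2R,3R,4R,6S)-4-[(tert-butyldimethylsilyl)oxy]-6-hydroxy-2-[(1Z)-2-iodoprop-1-en-1-yl]-6-methyl-7-oxooxepan-3-yl}prop-2-enoate
Product: 18 tert-butyl 2-{(2S,3R,4R,6S)-4-[(tert-butyldimethylsilyl)oxy]-6-hydroxy-6-methyl-2-[(1Z)-2-methyl-3-oxobut-1-en-1-yl]-7-oxooxepan-3-yl}prop-2-enoate, via enol ether 17 (not isolated)
Conditions: tributyl(1-ethoxyvinyl)stannane, Pd2(dba)3, AsPh3, CuI, NMP, rt; then 0.5 M HCl, THF, 0 °C
Reagents that add atoms: tributyl(1-ethoxyvinyl)stannane, CCOC(=C)[Sn](CCCC)(CCCC)CCCC; water, O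
Why: Stille coupling of the Z-vinyl iodide with retention, then mild hydrolysis of the enol ether, installs the methyl ketone (C3, C2) only after O6 is acylated, so the Z-γ-oxy enone cannot close to a furan.

Step 15
Reactants: 18 tert-butyl 2-{(2S,3R,4R,6S)-4-[(tert-butyldimethylsilyl)oxy]-6-hydroxy-6-methyl-2-[(1Z)-2-methyl-3-oxobut-1-en-1-yl]-7-oxooxepan-3-yl}prop-2-enoate
Product: 19 tert-butyl 2-{(2S,3R,4R,6S)-4-[(tert-butyldimethylsilyl)oxy]-6-methyl-6-[(methylsulfonyl)oxy]-2-[(1Z)-2-methyl-3-oxobut-1-en-1-yl]-7-oxooxepan-3-yl}prop-2-enoate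
Conditions: MsCl, Et3N, DMAP (cat.), CH2Cl2, 0 °C to rt
Reagents that add atoms: methanesulfonyl chloride, CS(=O)(=O)Cl
Why: Sulfene-type mesylation of the tertiary α-hydroxy lactone puts the leaving group on C10 with its configuration unchanged.

Step 16
Reactants: 19 tert-butyl 2-{(2S,3R,4R,6S)-4-[(tert-butyldimethylsilyl)oxy]-6-methyl-6-[(methylsulfonyl)oxy]-2-[(1Z)-2-methyl-3-oxobut-1-en-1-yl]-7-oxooxepan-3-yl}prop-2-enoate
Product: 22 tert-butyl (4Z,6S,7R,8R,10R)-8-[(tert-butyldimethylsilyl)oxy]-3,10-epoxy-6-hydroxy-1-oxogermacra-2,4,11(13)-trien-12-oate, via bridged hemiketal alkoxide 20 (not isolated), via ten-membered diketone mesylate 21 (not isolated)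
Conditions: LiN(SiMe3)2 (1.05 equiv), THF (0.005 M), −78 °C; then −78 to 0 °C; AcOH quench
Reagents that add atoms: none
Why: Proposed new method: LiN(SiMe3)2 removes a C2 proton of the methyl ketone, and because the cis C4=C5 bond holds this enolate five atoms from the lactone carbonyl, C2 adds to C1 in a 7-(enolendo)-exo-trig closure to the bridged hemiketal alkoxide 20, which collapses by C1–O6 cleavage to the ten-membered 1,3-diketone 21 (C2–C1 formed, a net three-atom ring expansion of the lactone to the carbocycle). Proton transfer from C2 to the freed C6 alkoxide gives the stabilised diketone enolate, which makes the acyl transfer irreversible, and its C3 oxygen then displaces the tertiary α-keto mesylate at C10 in a 5-exo-tet closure (O–C10 formed) to the 3(2H)-furanone. The closest known reaction types are the Baker–Venkataraman O-to-C acyl transfer and side-chain-insertion ring expansions of lactones for the first bond, and the base-induced cyclisation of α′-halo 1,3-diketones to 3(2H)-furanones for the second; neither has been run as a seven-to-ten ring expansion or on a stereodefined tertiary sulfonate. C10 is the only stereocentre touched and is set by inversion, (10S)-mesylate to (10R)-ether, so its configuration derives from (R)-2-methylglycidol, while C6, C7 and C8 are carried through. The step needs deprotonation at C2 rather than at C6 and C-acylation at C1 rather than attack on the acrylate, which kinetic deprotonation at −78 °C, one equivalent of base, high dilution and the seven-membered geometry should secure; it also needs substitution rather than elimination at C10, which the weakly basic diketone enolate and the intramolecular exo trajectory favour.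

Step 17
Reactants: 22 tert-butyl (4Z,6S,7R,8R,10R)-8-[(tert-butyldimethylsilyl)oxy]-3,10-epoxy-6-hydroxy-1-oxogermacra-2,4,11(13)-trien-12-oate
Product: 23 (4Z,6S,7R,8R,10R)-8-[(tert-butyldimethylsilyl)oxy]-3,10-epoxy-1-oxogermacra-2,4,11(13)-trien-12,6-olide
Conditions: TFA/CH2Cl2 (1:4), 0 °C
Reagents that add atoms: none
Why: Acidolysis of the tert-butyl ester and acid-catalysed 5-exo lactonisation of the C6 hydroxyl on C12 should give the trans-fused α-methylene-γ-butyrolactone, and only the 6,12-lactone can form because O8 stays silylated.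

Step 18
Reactants: 23 (4Z,6S,7R,8R,10R)-8-[(tert-butyldimethylsilyl)oxy]-3,10-epoxy-1-oxogermacra-2,4,11(13)-trien-12,6-olide
Product: 24 (4Z,6S,7S,8R,10R)-3,10-epoxy-8-hydroxy-1-oxogermacra-2,4,11(13)-trien-12,6-olide
Conditions: HF·pyridine, THF, 0 °C to rt
Reagents that add atoms: none
Why: Fluoride desilylation frees the C8 hydroxyl under conditions that should leave the methylene lactone and the furanone intact.

Step 19
Reactants: 25 acetaldehyde; 26 tert-butyl prop-2-enoate
Product: 27 tert-butyl 3-hydroxy-2-methylidenebutanoate (racemic)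
Conditions: DABCO, dioxane/H2O, rt
Reagents that add atoms: none
Why: Morita–Baylis–Hillman reaction joins the acrylate α-carbon to acetaldehyde; the racemic carbinol centre is lost in step 20.

Step 20
Reactants: 27 tert-butyl 3-hydroxy-2-methylidenebutanoate
Product: 29 tert-butyl (2E)-2-[(acetyloxy)methyl]but-2-enoate, via secondary acetate 28 (not isolated)
Conditions: Ac2O, Et3N, DMAP (cat.), CH2Cl2, 0 °C; then DABCO (cat.), THF, 60 °C
Reagents that add atoms: acetic anhydride, CC(=O)OC(C)=O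
Why: Acetylation followed by DABCO-catalysed SN2′–SN2′ allylic transposition of the Baylis–Hillman acetate should give the thermodynamic primary acetate with the E trisubstituted double bond.

Step 21
Reactants: 29 tert-butyl (2E)-2-[(acetyloxy)methyl]but-2-enoate
Product: 30 (2E)-2-[(acetyloxy)methyl]but-2-enoic acid
Conditions: TFA/CH2Cl2 (1:3), rt
Reagents that add atoms: none
Why: Acidolysis of the tert-butyl ester frees the acid without touching the acetate or the double-bond geometry.

Step 22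
Reactants: 24 (4Z,6S,7S,8R,10R)-3,10-epoxy-8-hydroxy-1-oxogermacra-2,4,11(13)-trien-12,6-olide; 30 (2E)-2-[(acetyloxy)methyl]but-2-enoic acid
Product: 31 (4Z,6S,7S,8R,10R)-8-{[(2E)-2-[(acetyloxy)methyl]but-2-enoyl]oxy}-3,10-epoxy-1-oxogermacra-2,4,11(13)-trien-12,6-olide (CNP0176571.1)
Conditions: 30, 2,4,6-Cl3C6H2COCl, Et3N, toluene, rt; then 24, DMAP, 0 °C to rt
Reagents that add atoms: none
Why: Yamaguchi esterification should acylate the hindered secondary C8 hydroxyl with retention at C8 and without isomerising the E-enoate.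

**Compound list**

1 | but-2-yn-1-ol | CC#CCO | starting material
2 | (2Z)-3-iodobut-2-en-1-ol | OC/C=C(/C)I | intermediate
3 | (2Z)-3-iodobut-2-enal | O=C/C=C(/C)I | intermediate
4 | tert-butyl 2-(bromomethyl)prop-2-enoate | C=C(CBr)C(=O)OC(C)(C)C | starting material
5 | tert-butyl (5Z)-4-hydroxy-6-iodo-2-methylidenehept-5-enoate (racemic) | CC(C)(C)OC(=O)C(=C)CC(O)/C=C(/C)I | intermediate
6 | tert-butyl (5Z)-6-iodo-2-methylidene-4-oxohept-5-enoate | CC(C)(C)OC(=O)C(=C)CC(=O)/C=C(/C)I | intermediate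
7 | [(2R)-2-methyloxiran-2-yl]methanol ((R)-2-methylglycidol) | OC[C@]1(C)CO1 | starting material
8 | (2S)-2-methylpent-4-ene-1,2-diol | C=CC[C@](C)(O)CO | intermediate
9 | (4S)-2,2,4-trimethyl-4-(prop-2-en-1-yl)-1,3-dioxolane | C=CC[C@@]1(C)COC(C)(C)O1 | intermediate
10 | 2-[(4S)-2,2,4-trimethyl-1,3-dioxolan-4-yl]acetaldehyde | O=CC[C@@]1(C)COC(C)(C)O1 | intermediate
11 | tert-butyl (3S,5Z)-3-{(1R)-1-hydroxy-2-[(4S)-2,2,4-trimethyl-1,3-dioxolan-4-yl]ethyl}-6-iodo-2-methylidene-4-oxohept-5-enoate | CC(C)(C)OC(=O)C(=C)[C@@H]([C@H](O)C[C@@]1(C)COC(C)(C)O1)C(=O)/C=C(/C)I | intermediate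
12 | tert-butyl (3S,5Z)-3-{(1R)-1-[(tert-butyldimethylsilyl)oxy]-2-[(4S)-2,2,4-trimethyl-1,3-dioxolan-4-yl]ethyl}-6-iodo-2-methylidene-4-oxohept-5-enoate | CC(C)(C)OC(=O)C(=C)[C@@H]([C@H](O[Si](C)(C)C(C)(C)C)C[C@@]1(C)COC(C)(C)O1)C(=O)/C=C(/C)I | intermediate
13 | tert-butyl (3R,4R,5Z)-3-{(1R)-1-[(tert-butyldimethylsilyl)oxy]-2-[(4S)-2,2,4-trimethyl-1,3-dioxolan-4-yl]ethyl}-4-hydroxy-6-iodo-2-methylidenehept-5-enoate | CC(C)(C)OC(=O)C(=C)[C@@H]([C@H](O[Si](C)(C)C(C)(C)C)C[C@@]1(C)COC(C)(C)O1)[C@@H](O)/C=C(/C)I | intermediate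
14 | tert-butyl (3R,4R,5Z)-3-{(1R,3S)-1-[(tert-butyldimethylsilyl)oxy]-3,4-dihydroxy-3-methylbutyl}-4-hydroxy-6-iodo-2-methylidenehept-5-enoate | CC(C)(C)OC(=O)C(=C)[C@@H]([C@H](O[Si](C)(C)C(C)(C)C)C[C@](C)(O)CO)[C@@H](O)/C=C(/C)I | intermediate
15 | (2S,4R,5R,6R,7Z)-5-[3-(tert-butoxy)-3-oxoprop-1-en-2-yl]-4-[(tert-butyldimethylsilyl)oxy]-2,6-dihydroxy-8-iodo-2-methylnon-7-enoic acid | CC(C)(C)OC(=O)C(=C)[C@@H]([C@H](O[Si](C)(C)C(C)(C)C)C[C@](C)(O)C(=O)O)[C@@H](O)/C=C(/C)I | intermediate
16 | tert-butyl 2-{(2R,3R,4R,6S)-4-[(tert-butyldimethylsilyl)oxy]-6-hydroxy-2-[(1Z)-2-iodoprop-1-en-1-yl]-6-methyl-7-oxooxepan-3-yl}prop-2-enoate | CC(C)(C)OC(=O)C(=C)[C@H]1[C@H](O[Si](C)(C)C(C)(C)C)C[C@](C)(O)C(=O)O[C@H]1/C=C(/C)I | intermediate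
17 | tert-butyl 2-{(2S,3R,4R,6S)-4-[(tert-butyldimethylsilyl)oxy]-2-[(1Z)-3-ethoxy-2-methylbuta-1,3-dien-1-yl]-6-hydroxy-6-methyl-7-oxooxepan-3-yl}prop-2-enoate (not isolated) | CC(C)(C)OC(=O)C(=C)[C@H]1[C@H](O[Si](C)(C)C(C)(C)C)C[C@](C)(O)C(=O)O[C@H]1/C=C(/C)C(=C)OCC | intermediate
18 | tert-butyl 2-{(2S,3R,4R,6S)-4-[(tert-butyldimethylsilyl)oxy]-6-hydroxy-6-methyl-2-[(1Z)-2-methyl-3-oxobut-1-en-1-yl]-7-oxooxepan-3-yl}prop-2-enoate | CC(C)(C)OC(=O)C(=C)[C@H]1[C@H](O[Si](C)(C)C(C)(C)C)C[C@](C)(O)C(=O)O[C@H]1/C=C(/C)C(C)=O | intermediate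
19 | tert-butyl 2-{(2S,3R,4R,6S)-4-[(tert-butyldimethylsilyl)oxy]-6-methyl-6-[(methylsulfonyl)oxy]-2-[(1Z)-2-methyl-3-oxobut-1-en-1-yl]-7-oxooxepan-3-yl}prop-2-enoate | CC(C)(C)OC(=O)C(=C)[C@H]1[C@H](O[Si](C)(C)C(C)(C)C)C[C@](C)(OS(C)(=O)=O)C(=O)O[C@H]1/C=C(/C)C(C)=O | intermediate
20 | lithium alkoxide of the bridged hemiketal (11-oxabicyclo[4.4.1]undecenone core; C1 bonded to O6, O−, C2 and C10; not isolated) | CC(C)(C)OC(=O)C(=C)[C@H]1[C@H](O[Si](C)(C)C(C)(C)C)C[C@](C)(OS(C)(=O)=O)[C@@]2([O-])CC(=O)/C(C)=C\[C@@H]1O2.[Li+] | intermediate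
21 | tert-butyl (4Z,6S,7R,8R,10S)-8-[(tert-butyldimethylsilyl)oxy]-6-hydroxy-10-[(methylsulfonyl)oxy]-1,3-dioxogermacra-4,11(13)-dien-12-oate (present as its lithium enolate; not isolated) | CC(C)(C)OC(=O)C(=C)[C@H]1[C@H](O[Si](C)(C)C(C)(C)C)C[C@](C)(OS(C)(=O)=O)C(=O)CC(=O)/C(C)=C\[C@@H]1O | intermediate
22 | tert-butyl (4Z,6S,7R,8R,10R)-8-[(tert-butyldimethylsilyl)oxy]-3,10-epoxy-6-hydroxy-1-oxogermacra-2,4,11(13)-trien-12-oate | CC(C)(C)OC(=O)C(=C)[C@H]1[C@H](O[Si](C)(C)C(C)(C)C)C[C@@]2(C)OC(=CC2=O)/C(C)=C\[C@@H]1O | intermediate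
23 | (4Z,6S,7R,8R,10R)-8-[(tert-butyldimethylsilyl)oxy]-3,10-epoxy-1-oxogermacra-2,4,11(13)-trien-12,6-olide | C=C1C(=O)O[C@H]2/C=C(/C)C3=CC(=O)[C@@](C)(C[C@@H](O[Si](C)(C)C(C)(C)C)[C@H]12)O3 | intermediate
24 | (4Z,6S,7S,8R,10R)-3,10-epoxy-8-hydroxy-1-oxogermacra-2,4,11(13)-trien-12,6-olide | C=C1C(=O)O[C@H]2/C=C(/C)C3=CC(=O)[C@@](C)(C[C@@H](O)[C@H]12)O3 | intermediate
25 | acetaldehyde | CC=O | starting material
26 | tert-butyl prop-2-enoate | C=CC(=O)OC(C)(C)C | starting material
27 | tert-butyl 3-hydroxy-2-methylidenebutanoate (racemic) | CC(O)C(=C)C(=O)OC(C)(C)C | intermediate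
28 | tert-butyl 3-(acetyloxy)-2-methylidenebutanoate (racemic; not isolated) | CC(OC(C)=O)C(=C)C(=O)OC(C)(C)C | intermediate
29 | tert-butyl (2E)-2-[(acetyloxy)methyl]but-2-enoate | CC(C)(C)OC(=O)/C(=C/C)COC(C)=O | intermediate
30 | (2E)-2-[(acetyloxy)methyl]but-2-enoic acid | OC(=O)/C(=C/C)COC(C)=O | intermediate
31 | (4Z,6S,7S,8R,10R)-8-{[(2E)-2-[(acetyloxy)methyl]but-2-enoyl]oxy}-3,10-epoxy-1-oxogermacra-2,4,11(13)-trien-12,6-olide (CNP0176571.1) | C=C1C(=O)O[C@H]2/C=C(/C)C3=CC(=O)[C@@](C)(C[C@@H](OC(=O)/C(=C/C)COC(C)=O)[C@H]12)O3 | target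

**Totals and risks**

Total step count: 22. Longest linear sequence: 16 steps (steps 1–4, 8–18 and 22).

Step 16 (ring expansion with furanone closure). What may go wrong: the enolate may add to C1 without the hemiketal collapsing, base may be consumed by deprotonation at C6 or by elimination of methanesulfonic acid, or ionisation at C10 may erode the inversion. The fallback uses known reactions only, sets out from 13 and comes back at 23. TFA in wet CH2Cl2 removes the tert-butyl ester and the acetonide of 13, and the C6 hydroxyl closes on C12 to the butyrolactone diol F1, so the natural lactone is made first and no acyl transfer is needed. Parikh–Doering oxidation (SO3·pyridine, DMSO, iPr2NEt) of the primary alcohol gives the α-hydroxy aldehyde F2, and MsCl/Et3N gives the α-mesyloxy aldehyde F3. Stille coupling with tributyl(1-ethoxyvinyl)stannane gives the enol ether F4, which is brominated without isolation (NBS, THF/H2O, 0 °C) to the bromomethyl ketone F5. A chromium Reformatsky macroaldol (CrCl2, LiI, THF, high dilution) closes the ten-membered ring at C1–C2 to the β-hydroxy ketone F6. Dess–Martin oxidation gives the 1,3-diketone mesylate F7, and K2CO3 in DMF closes the furanone by the known cyclisation of α′-leaving-group 1,3-diketones to give 23.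

Step 13 (seven-membered lactonisation). What may go wrong: ring closure of the hindered mixed anhydride may be slow, so that intermolecular esterification (oligomer formation) or acylation of the tertiary hydroxyl takes over. The fallback sets out from 14, comes back at 16 and closes the ring at the alcohol oxidation level. TEMPO (cat.) with PhI(OAc)2 in CH2Cl2 oxidises the primary alcohol of 14 to the aldehyde, which is trapped by the C6 hydroxyl as the seven-membered lactol F8 and oxidised further in the same flask to 16, so no carboxyl activation is required.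

Step 10 (CBS reduction). What may go wrong: facial selectivity may be poor because both groups on the ketone are bulky, and 1,4-reduction may compete. The fallback sets out from 12, comes back at 13 and replaces reagent control by separation and inversion. Luche reduction (NaBH4, CeCl3·7H2O, MeOH, −78 °C) should give 13 together with its C6 epimer F9. After separation, F9 is converted by Mitsunobu inversion (4-nitrobenzoic acid, PPh3, DIAD, THF) into the 4-nitrobenzoate F10, which has the configuration of 13, and methanolysis (K2CO3, MeOH, 0 °C) returns 13.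

Further compounds
F1 | step 16 | butyrolactone diol: 12,6-lactone with (1Z)-2-iodoprop-1-enyl on C6, 8-OTBS, 10-hydroxy, 1-hydroxy (6R,7R,8R,10S) | C=C1C(=O)O[C@@H](/C=C(/C)I)[C@@H]1[C@H](O[Si](C)(C)C(C)(C)C)C[C@](C)(O)CO
F2 | step 16 | α-hydroxy aldehyde (C1 aldehyde of F1) | C=C1C(=O)O[C@@H](/C=C(/C)I)[C@@H]1[C@H](O[Si](C)(C)C(C)(C)C)C[C@](C)(O)C=O
F3 | step 16 | α-mesyloxy aldehyde (10-mesylate of F2) | C=C1C(=O)O[C@@H](/C=C(/C)I)[C@@H]1[C@H](O[Si](C)(C)C(C)(C)C)C[C@](C)(OS(C)(=O)=O)C=O
F4 | step 16 | enol ether from Stille coupling of F3 (not isolated) | C=C1C(=O)O[C@@H](/C=C(/C)C(=C)OCC)[C@@H]1[C@H](O[Si](C)(C)C(C)(C)C)C[C@](C)(OS(C)(=O)=O)C=O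
F5 | step 16 | bromomethyl ketone (Z-enone, C2 bromide) | C=C1C(=O)O[C@@H](/C=C(/C)C(=O)CBr)[C@@H]1[C@H](O[Si](C)(C)C(C)(C)C)C[C@](C)(OS(C)(=O)=O)C=O
F6 | step 16 | ten-membered β-hydroxy ketone (1-hydroxy-3-oxo, 10-mesylate, 8-OTBS, 12,6-olide; C1 epimers) | C=C1C(=O)O[C@H]2/C=C(/C)C(=O)CC(O)[C@@](C)(OS(C)(=O)=O)C[C@@H](O[Si](C)(C)C(C)(C)C)[C@H]12
F7 | step 16 | ten-membered 1,3-diketone mesylate (1,3-dioxo, 10S-mesylate, 8-OTBS, 12,6-olide) | C=C1C(=O)O[C@H]2/C=C(/C)C(=O)CC(=O)[C@@](C)(OS(C)(=O)=O)C[C@@H](O[Si](C)(C)C(C)(C)C)[C@H]12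
F8 | step 13 | seven-membered lactol of 14 (C1 hemiacetal with O6; anomers; not isolated) | CC(C)(C)OC(=O)C(=C)[C@H]1[C@H](O[Si](C)(C)C(C)(C)C)C[C@](C)(O)C(O)O[C@H]1/C=C(/C)I
F9 | step 10 | C4 epimer of 13 (heptenoate numbering; C6 of the target) | CC(C)(C)OC(=O)C(=C)[C@@H]([C@H](O[Si](C)(C)C(C)(C)C)C[C@@]1(C)COC(C)(C)O1)[C@H](O)/C=C(/C)I
F10 | step 10 | 4-nitrobenzoate of 13 | CC(C)(C)OC(=O)C(=C)[C@@H]([C@H](O[Si](C)(C)C(C)(C)C)C[C@@]1(C)COC(C)(C)O1)[C@@H](OC(=O)c1ccc(cc1)[N+](=O)[O-])/C=C(/C)I
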